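**Retrosynthetic overview**

- Ring numbering used throughout is that of the quinone: C1 (=O), C2 (OH), C3 (hexadecyl), C4 (=O), C5 (OMe), C6 (H). The strategy rests on the segment C1(=O)–C6H=C5(OMe)–C4(=O), a cis-2-ene-1,4-dicarbonyl unit that is a ring-opened, oxidised 3-methoxyfuran. C2–C3 with its chain is the C=O and α-CH2 of a stearoyl group.
- The hydroxyquinone comes from 3-hexadecyl-5-methoxybenzene-1,2,4-triol by oxidation of the para C1/C4 hydroxyl pair.
- The triol comes from 1-(4-methoxyfuran-2-yl)octadecan-1-one: oxidative furan opening to the cis-enedione aldehyde, then aldol closure of the C3–C4 bond (the only ring formation) and aromatisation.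
- The furyl ketone comes from 3-methoxyfuran: silyl block at C2, lithiation at C5, acylation with the Weinreb amide of stearic acid, removal of silicon.

Key step: step 5

Remark: the target has no stereocentre; dimethyldioxirane is used as a titrated solution in acetone.

**Step 1**
Reactants: 1 stearoyl chloride; 2 N,O-dimethylhydroxylamine hydrochloride
Product: 3 N-methoxy-N-methyloctadecanamide
Conditions: Et3N (2.2 equiv), CH2Cl2, 0 °C → rt
Reagents that add atoms: N,O-dimethylhydroxylamine hydrochloride, CNOC.Cl
Why: N-acylation of the hydroxylamine by the acid chloride (Weinreb amide formation) is fast and clean, and Et3N takes up both equivalents of HCl.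

**Step 2**
Reactants: 4 3-methoxyfuran; 5 chlorotrimethylsilane
Product: 6 (3-methoxyfuran-2-yl)trimethylsilane
Conditions: n-BuLi (1.05 equiv), THF, −78 → 0 °C; then Me3SiCl, −78 °C → rt
Reagents that add atoms: chlorotrimethylsilane, C[Si](C)(C)Cl
Why: Directed ortho-lithiation should occur at C2, which is both α to the ring oxygen and ortho to the methoxy group, and silylation of the furyllithium blocks this most reactive position.

**Step 3**
Reactants: 6 (3-methoxyfuran-2-yl)trimethylsilane; 3 N-methoxy-N-methyloctadecanamide
Product: 7 1-[4-methoxy-5-(trimethylsilyl)furan-2-yl]octadecan-1-one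
Conditions: n-BuLi (1.1 equiv), THF, −78 → 0 °C; then 3, −78 °C → rt; H2O quench
Reagents that add atoms: N-methoxy-N-methyloctadecanamide, CCCCCCCCCCCCCCCCCC(=O)N(C)OC
Why: With C2 blocked, α-lithiation should take place at C5 in preference to the β-position C4, and the Weinreb ketone synthesis stops at the ketone because the chelated tetrahedral adduct persists until work-up.

**Step 4**
Reactants: 7 1-[4-methoxy-5-(trimethylsilyl)furan-2-yl]octadecan-1-one
Product: 8 1-(4-methoxyfuran-2-yl)octadecan-1-one
Conditions: Bu4NF·3H2O (1.1 equiv), THF, 0 °C → rt
Reagents that add atoms: none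
Why: Fluoride-induced protodesilylation should proceed because the carbanion character developing at the furan carbon is stabilised by the ring oxygen, the adjacent methoxy group and the 2-acyl group, while the enol ether and the ketone tolerate these non-acidic conditions.

**Step 5**
Reactants: 8 1-(4-methoxyfuran-2-yl)octadecan-1-one
Product: 11 3-hexadecyl-5-methoxybenzene-1,2,4-triol, via cis-enedione aldehyde 9 (not isolated), via cyclic aldol adduct 10 (not isolated)
Conditions: dimethyldioxirane (1.0 equiv, acetone), CH2Cl2, −78 → −20 °C, dark, Ar; volatiles removed at ≤ 0 °C; then DBU (0.2 equiv), degassed CH2Cl2, −40 → 0 °C; AcOH quench, degassed aq. NaH2PO4/Na2S2O4 work-up under Ar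
Reagents that add atoms: dimethyldioxirane, CC1(C)OO1
Why: Proposed new method: dimethyldioxirane should epoxidise the enol-ether C4=C5 bond of the furan, and the epoxide should open to the cis-enedione aldehyde 9, in which the ring-opened furan C2 and the stearoyl C=O form a 1,2-diketone and furan C5 has become an aldehyde; the closest known reaction types are the dioxirane opening of furans to cis-2-ene-1,4-diones and the base-mediated intramolecular aldol cyclisation of 1,2-diketones, which have not been run together in one flask to give an arene. DBU then enolises the diketone toward its CH2 group, and this carbon (C3) adds to the aldehyde carbon (C4) in a 6-(enolendo)-exo-trig aldol closure, enolendo because both C2 and C3 of the enolate lie in the new ring, which is the only ring formed. Adduct 10 is a keto tautomer of the arene, so enolisation at C2 and loss of the doubly vinylogous C4–H should give triol 11 with aromatisation as the driving force. The two stereocentres of 10 (C3 and C4) form without control and vanish on aromatisation, so no stereochemical element has to be set. The step needs the cis geometry of 9 to survive until closure, which the furan ring of origin supplies and which cold, dark, acid-free conditions and a hindered amidine base preserve, and it needs tautomerisation to outrun E1cB loss of water to the ortho-quinone, which the absence of acid favours because hydroxide is a poor leaving group. Regiochemistry needs no control, since the methoxy group sits on furan C4 and so ends on C5 beside the aldehyde-derived C4–OH.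

**Step 6**
Reactants: 11 3-hexadecyl-5-methoxybenzene-1,2,4-triol
Product: 12 3-hexadecyl-2-hydroxy-5-methoxycyclohexa-2,5-diene-1,4-dione
Conditions: Ag2O (2 equiv), MgSO4, Et2O, rt, dark; filtration; 0.5 M HCl wash
Reagents that add atoms: none
Why: Hydroquinone-to-quinone oxidation of the para C1/C4 hydroxyl pair should give the 2-hydroxy-1,4-benzoquinone, the stable tautomer, leaving the C2 hydroxyl and C5 methoxy groups in place.

**Compound list**

1 | stearoyl chloride (octadecanoyl chloride) | CCCCCCCCCCCCCCCCCC(=O)Cl | starting material
2 | N,O-dimethylhydroxylamine hydrochloride | CNOC.Cl | starting material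
3 | N-methoxy-N-methyloctadecanamide | CCCCCCCCCCCCCCCCCC(=O)N(C)OC | intermediate
4 | 3-methoxyfuran | COc1ccoc1 | starting material
5 | chlorotrimethylsilane | C[Si](C)(C)Cl | starting material
6 | (3-methoxyfuran-2-yl)trimethylsilane | COc1ccoc1[Si](C)(C)C | intermediate
7 | 1-[4-methoxy-5-(trimethylsilyl)furan-2-yl]octadecan-1-one | CCCCCCCCCCCCCCCCCC(=O)c1cc(OC)c([Si](C)(C)C)o1 | intermediate
8 | 1-(4-methoxyfuran-2-yl)octadecan-1-one | CCCCCCCCCCCCCCCCCC(=O)c1cc(OC)co1 | intermediate
9 | (2E)-2-methoxy-4,5-dioxodocos-2-enal, the cis-enedione aldehyde (formyl and acyl carbons on the same side of the C=C bond) | CCCCCCCCCCCCCCCCCC(=O)C(=O)/C=C(\C=O)OC | intermediate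
10 | 3-hexadecyl-4-hydroxy-5-methoxycyclohex-5-ene-1,2-dione (mixture of diastereomers at C3/C4, not controlled) | CCCCCCCCCCCCCCCCC1C(O)C(OC)=CC(=O)C1=O | intermediate
11 | 3-hexadecyl-5-methoxybenzene-1,2,4-triol | CCCCCCCCCCCCCCCCc1c(O)c(O)cc(OC)c1O | intermediate
12 | 3-hexadecyl-2-hydroxy-5-methoxycyclohexa-2,5-diene-1,4-dione | CCCCCCCCCCCCCCCCC1=C(O)C(=O)C=C(OC)C1=O | target

**Step count**

Total steps: 6. Longest linear sequence: 5 (steps 2 to 6 from 3-methoxyfuran; step 1 is a one-step side branch).

**Steps most likely to fail**

1. Step 5. The cis-enedione may isomerise to the trans form before it can close, the furan epoxide may rearrange instead of opening, or the aldol adduct may lose water or oligomerise instead of aromatising. The fallback uses known chemistry, sets out from Weinreb amide 3 and returns at target 12. Commercial 1,2,4,5-tetramethoxybenzene would be lithiated between two methoxy groups (n-BuLi, TMEDA, THF, 0 °C) and acylated with 3 to give 1-(2,3,5,6-tetramethoxyphenyl)octadecan-1-one F1. Ionic hydrogenation of this electron-rich aryl ketone (Et3SiH, CF3CO2H, rt) would give 3-hexadecyl-1,2,4,5-tetramethoxybenzene F2. Oxidative demethylation with (NH4)2Ce(NO3)6 in MeCN/H2O at 0 °C would give 3-hexadecyl-2,5-dimethoxycyclohexa-2,5-diene-1,4-dione F3; either para pair gives the same quinone by symmetry. Acid hydrolysis (70% HClO4, 1,4-dioxane, rt) should then remove first the methoxy group flanked by the chain, which is twisted out of conjugation, to give 12.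

2. Step 4. Cleavage of the C–Si bond by fluoride may stall, or the basic medium may cause self-condensation of the enolisable ketone. The fallback avoids silicon, sets out from 3-methoxyfuran 4 and returns at 8. C2-lithiation (n-BuLi, THF) and carboxylation with CO2 would give 3-methoxyfuran-2-carboxylic acid F4, in which the carboxylate is the blocking group. The dianion formed with LiN(i-Pr)2 (2.2 equiv, THF, −78 °C) should be lithiated at C5, and acylation with 3 would give 3-methoxy-5-octadecanoylfuran-2-carboxylic acid F5. Protodecarboxylation (Ag2CO3 cat., AcOH, DMSO, 120 °C) would give 8.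

3. Step 3. Metalation may be incomplete or misdirected, by deprotonation at C4 beside the methoxy group or by attack of butyllithium at silicon. The fallback replaces lithiation by catalytic C–H functionalisation, sets out from 6 and returns at 7. Borylation with [Ir(OMe)(cod)]2, 4,4'-di-tert-butyl-2,2'-bipyridine and bis(pinacolato)diboron in THF at 50 °C should occur at C5, the only free α-position, to give [3-methoxy-5-(4,4,5,5-tetramethyl-1,3,2-dioxaborolan-2-yl)furan-2-yl]trimethylsilane F6. Anhydrous acyl Suzuki–Miyaura coupling with stearoyl chloride 1 (Pd(PPh3)4, K3PO4, toluene, 80 °C) would give 7.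

**Further compounds**

F1 | step 5 | 1-(2,3,5,6-tetramethoxyphenyl)octadecan-1-one | CCCCCCCCCCCCCCCCCC(=O)c1c(OC)c(OC)cc(OC)c1OC
F2 | step 5 | 3-hexadecyl-1,2,4,5-tetramethoxybenzene | CCCCCCCCCCCCCCCCc1c(OC)c(OC)cc(OC)c1OC
F3 | step 5 | 3-hexadecyl-2,5-dimethoxycyclohexa-2,5-diene-1,4-dione | CCCCCCCCCCCCCCCCC1=C(OC)C(=O)C=C(OC)C1=O
F4 | step 4 | 3-methoxyfuran-2-carboxylic acid | COc1ccoc1C(=O)O
F5 | step 4 | 3-methoxy-5-octadecanoylfuran-2-carboxylic acid | CCCCCCCCCCCCCCCCCC(=O)c1cc(OC)c(C(=O)O)o1
F6 | step 3 | [3-methoxy-5-(4,4,5,5-tetramethyl-1,3,2-dioxaborolan-2-yl)furan-2-yl]trimethylsilane | COc1cc(B2OC(C)(C)C(C)(C)O2)oc1[Si](C)(C)C
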